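**Assumption:** Fertidin is taken exactly as the SMILES shows, i.e. the 6‑O‑p‑anisate of jaeschkeanadiol (trans‑fused daucane; daucane numbering C1–C10 is used in the explanations).

## Retrosynthetic overview
1. Final C6–O ester: selective acylation of the secondary OH of jaeschkeanadiol (12).
2. Seven‑membered ring formed last, by RCM of the C8=C9 bond (allyl on C1 + methallyl on C6).
3. C4 carbinol: isopropyl‑cerium addition to a cyclopentanone, anti to the C5 side chain.
4. C5–C6 bond: anti‑selective boron aldol of a regiodefined cyclopentanone enolate with 3‑methylbut‑3‑enal.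
5. C1 quaternary centre (and the five‑membered ring, which is present from the start): Cu‑catalysed asymmetric conjugate addition of Me to 3‑allylcyclopentenone, with enolate trapping.

## Route

**Step 1**
Reactants: 1, 3‑ethoxycyclopent‑2‑en‑1‑one; 2, allylmagnesium bromide
Product: 3, 3‑allylcyclopent‑2‑en‑1‑one
Conditions: allylMgBr, THF, 0 °C; then 1 M HCl, 0 °C, 10 min
Reagents that add atoms: allylmagnesium bromide, C=CC[Mg]Br
Why: Stork–Danheiser sequence: 1,2‑addition to the vinylogous ester carbonyl, then acid hydrolysis with loss of ethanol gives the transposed 3‑substituted enone; the cold, brief acid step limits isomerisation into conjugation.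

**Step 2**
Reactants: 3; 4, trimethylaluminium; 5, trimethylsilyl triflate
Product: 6, (R)‑trimethyl{[3‑methyl‑3‑(prop‑2‑en‑1‑yl)cyclopent‑1‑en‑1‑yl]oxy}silane
Conditions: Me3Al, Cu(OTf)2 (5 mol %), chiral sulfonate‑bridged NHC–Ag complex (2.5 mol %; the enantiomer giving the R product), THF, −78 °C; then TMSOTf, −78 → 0 °C
Reagents that add atoms: trimethylaluminium, C[Al](C)C; TMSOTf, C[Si](C)(C)OS(=O)(=O)C(F)(F)F
Why: Catalytic asymmetric conjugate addition of Me to the β‑substituted cyclopentenone sets the C1 quaternary centre under catalyst control; O‑silylation of the aluminium enolate fixes the enolate regiochemistry at C4=C5, next to the quaternary carbon.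

**Step 3**
Reactants: 7, 3‑methylbut‑3‑en‑1‑ol
Product: 8, 3‑methylbut‑3‑enal (used at once as a cold solution)
Conditions: Dess–Martin periodinane, NaHCO3, CH2Cl2, 0 °C
Reagents that add atoms: none
Why: Buffered, base‑free Dess–Martin oxidation gives the β,γ‑unsaturated aldehyde without isomerisation to prenal.

**Step 4**
Reactants: 6; 8
Product: 9, (2S,3R)‑2‑[(1S)‑1‑hydroxy‑3‑methylbut‑3‑en‑1‑yl]‑3‑methyl‑3‑(prop‑2‑en‑1‑yl)cyclopentan‑1‑one
Conditions: MeLi, THF, 0 °C; Cy2BCl, −78 °C; then 8, −78 → −20 °C; pH 7 buffer, H2O2, MeOH, 0 °C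
Reagents that add atoms: 3‑methylbut‑3‑enal (8), CC(=C)CC=O
Why: MeLi releases the regiodefined lithium enolate, which is transmetalated to boron; the cyclic (E)‑boron enolate reacts through a Zimmerman–Traxler chair to give the anti aldol (C5/C6), and the aldehyde enters anti to the larger allyl group, i.e. cis to the C1 methyl.

**Step 5**
Reactants: 9; 10, isopropylmagnesium chloride
Product: 11, (1R,2S,3R)‑2‑[(1S)‑1‑hydroxy‑3‑methylbut‑3‑en‑1‑yl]‑3‑methyl‑1‑(propan‑2‑yl)‑3‑(prop‑2‑en‑1‑yl)cyclopentan‑1‑ol
Conditions: i‑PrMgCl (3.5 equiv), anhydrous CeCl3, THF, −78 → −40 °C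
Reagents that add atoms: isopropylmagnesium chloride, CC(C)[Mg]Cl
Why: Imamoto organocerium 1,2‑addition suppresses enolisation and retro‑aldol of the chelated aldolate; the nucleophile attacks the ketone face anti to the adjacent C5 side chain, giving the tertiary OH cis to that chain (C4).

**Step 6**
Reactants: 11
Product: 12, jaeschkeanadiol, (3R,3aS,4S,8aR)‑6,8a‑dimethyl‑3‑(propan‑2‑yl)‑1,2,3,3a,4,5,8,8a‑octahydroazulene‑3,4‑diol
Conditions: Grubbs II (5 mol %), CH2Cl2 (2 mM), 40 °C
Reagents that add atoms: none
Why: Ring‑closing metathesis of the allyl and methallyl groups (loss of ethylene) forms the trisubstituted C8=C9 alkene; the trans arrangement of the two chains on the cyclopentane gives the trans‑fused hydroazulene, and no stereocentre is touched.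

**Step 7**
Reactants: 12; 13, 4‑methoxybenzoyl chloride
Product: 14, Fertidin, (3R,3aS,4S,8aR)‑3‑hydroxy‑6,8a‑dimethyl‑3‑(propan‑2‑yl)‑1,2,3,3a,4,5,8,8a‑octahydroazulen‑4‑yl 4‑methoxybenzoate
Conditions: 4‑MeOC6H4COCl, Et3N, DMAP, CH2Cl2, 0 °C → rt
Reagents that add atoms: 4‑methoxybenzoyl chloride, COc1ccc(cc1)C(Cl)=O
Why: DMAP‑catalysed acylation takes only the secondary C6–OH; the tertiary C4–OH is too hindered, and configuration is retained.

## Compound list
1 | 3‑ethoxycyclopent‑2‑en‑1‑one | CCOC1=CC(=O)CC1 | starting material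
2 | allylmagnesium bromide | C=CC[Mg]Br | starting material
3 | 3‑allylcyclopent‑2‑en‑1‑one | C=CCC1=CC(=O)CC1 | intermediate
4 | trimethylaluminium | C[Al](C)C | starting material
5 | trimethylsilyl triflate | C[Si](C)(C)OS(=O)(=O)C(F)(F)F | starting material
6 | (R)‑3‑allyl‑3‑methyl‑1‑(trimethylsilyloxy)cyclopent‑1‑ene | C=CC[C@@]1(C)CCC(O[Si](C)(C)C)=C1 | intermediate
7 | 3‑methylbut‑3‑en‑1‑ol | CC(=C)CCO | starting material
8 | 3‑methylbut‑3‑enal | CC(=C)CC=O | intermediate
9 | (2S,3R)‑3‑allyl‑2‑[(1S)‑1‑hydroxy‑3‑methylbut‑3‑enyl]‑3‑methylcyclopentanone | O[C@@H](CC(C)=C)[C@@H]1[C@@](C)(CC=C)CCC1=O | intermediate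
10 | isopropylmagnesium chloride | CC(C)[Mg]Cl | starting material
11 | (1R,2S,3R)‑3‑allyl‑2‑[(1S)‑1‑hydroxy‑3‑methylbut‑3‑enyl]‑1‑isopropyl‑3‑methylcyclopentan‑1‑ol | O[C@@H](CC(C)=C)[C@@H]1[C@@](C)(CC=C)CC[C@@]1(O)C(C)C | intermediate
12 | jaeschkeanadiol | O[C@H]1CC(C)=CC[C@@]2(C)CC[C@@](O)(C(C)C)[C@H]12 | intermediate
13 | 4‑methoxybenzoyl chloride | COc1ccc(cc1)C(Cl)=O | starting material
14 | Fertidin | COc1ccc(C(=O)O[C@H]2CC(C)=CC[C@@]3(C)CC[C@@](O)(C(C)C)[C@H]23)cc1 | target

## Summary
Total steps: 7. Longest linear sequence: 6 (steps 1, 2, 4, 5, 6, 7).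

Three steps most likely to fail:

1. **Step 4 (aldol).** This is the weakest step. The enolate face is differentiated only by CH3 versus CH2CH=CH2 on C1, so the C5 diastereoselectivity may be modest (I estimate a few to one) and the wrong isomer would have to be separated. Aldehyde 8 is also prone to isomerisation.
 Fallback: set the C1/C5 pair by an Ireland–Claisen rearrangement (chair transition state) of the (E)‑3‑methylhexa‑2,5‑dienyl ester of an enantiopure 3‑silyloxy‑5‑methylhex‑5‑enoic acid, then close the cyclopentanone by Rh‑catalysed 4‑pentenal hydroacylation to rejoin the route at protected 9. If only C6 is wrong, oxidise it (Dess–Martin) and reduce with Me4NBH(OAc)3, directed by the C4–OH, to give the anti‑1,3‑diol.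

2. **Step 5 (i‑Pr addition).** The ketone is hindered and enolisable, and the substrate is a β‑hydroxy ketone, so enolisation, reduction or retro‑aldol could compete.
 Fallback: reorder the route. Protect C6–OH, do the RCM first, and add the nucleophile to the trans‑fused bicyclic ketone, where the axial angular methyl also blocks the β‑face. Isopropenyl‑cerium followed by selective hydrogenation of the 1,1‑disubstituted alkene is a further option.

3. **Step 2 (asymmetric conjugate addition).** The ee on a five‑membered enone is likely around 85–95 %, and the skipped diene in 3 is sensitive to Lewis acid. Enantiopurity would be upgraded by recrystallising 12 or 14.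
 Fallback: make the quaternary centre by Pd‑catalysed decarboxylative asymmetric allylic alkylation of the allyl β‑ketoester of 3‑isobutoxycyclopent‑2‑enone (after C‑methylation). Reduction and hydrolysis then give 4‑allyl‑4‑methylcyclopent‑2‑enone, whose α′‑enolate (LDA) is the same C5 enolate; the extra ring alkene is removed later by Stryker conjugate reduction.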